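**The question.** How much of the substrate has become product in the flask at 5.0 d, has the reaction stopped there, and where does it end?

| flask | substrate | solid reagent | free catalyst | remark | time |
|---|---|---|---|---|---|
| alder | 0.010 M (in portions, 4) | 0.020 M | 10 µM | run made earlier; portions every 30 h |  |
| ash | 0.010 M (in portions, 4) | 0.045 M | 10 µM | run made earlier; portions every 30 h |  |
| larch | 0.0050 M (in portions, 4) | 0.030 M | 10 µM | run made earlier; portions every 30 h |  |
| flask | 0.010 M (in portions, 4) | 0.0300 M | 10 µM | the portions of substrate follow each other after 30 h, the first at the start | 5.0 d |

| run | time / d | product / % |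
|---|---|---|
| alder | 0.333 | 2.4 |
| alder | 1.04 | 9.3 |
| alder | 1.67 | 18.6 |
| alder | 3.00 | 39.1 |
| alder | 4.00 | 55.9 |
| ash | 0.333 | 2.4 |
| ash | 1.04 | 9.2 |
| ash | 1.67 | 17.7 |
| ash | 3.00 | 39.9 |
| ash | 4.00 | 56.2 |
| larch | 0.333 | 3.4 |
| larch | 0.625 | 5.6 |
| larch | 1.04 | 9.5 |
| larch | 2.00 | 23.8 |
| larch | 4.00 | 58.2 |

(each reading ± 0.5 percentage points)

- given per volume of solution although it is solid: solid reagent
- at the start none of the solid reagent is in solution
- the reaction counts as stopped when no species that holds the substrate changes by six tenths of a point or more over the second half of the time

1. which holds at 5.0 d: what has brought the reaction to rest, or that it has not come to rest (for what has run out or reacted, a solid counts together with what of it has only dissolved) (forward and back rates have come level / all of the substrate has reacted / no working catalyst is left / it is still moving / the partner has run out first)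
2. product at 5.0 d, in percent of the substrate charged
3. amount of product if the flask were left three thousand times as long, in percent of the substrate charged

**The constant.** In the flask, substrate is the limiting reagent, 0.010 M against 0.0300 M of solid reagent, so I keep its books. Alder and ash hold 0.020 M and 0.045 M of solid reagent, yet read 55.9% and 56.2% at 4.00 d. Larch has half the substrate, with 0.030 M of solid reagent, which lies between the amounts in alder and ash, and reads 58.2%. I therefore treat the loss as pseudo-first-order: each portion shrinks by its own age. The portion constant, the fraction of its remaining substrate that a portion loses per day, I read from the first portion, between the readings at 0.333 d and 1.04 d in the three runs, before the second portion arrives. Their mean is 0.497 d⁻¹. Carried to 4.00 d in alder, it gives 56.3% product, against the 55.9% read.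

**The ledger.** By my reckoning, in the flask at 5.0 d, the four portions, oldest first, hold 2.08%, 3.88%, 7.22% and 13.4% of the charge as substrate. The catalyst, at 10 µM, can hold hardly any of it. So 26.6% is left and my books close at 73.4% product, still moving. With more solid reagent than substrate in the flask's charge, I expect the entries to keep shrinking towards full conversion.

**The forecast.** The forecast gives 73% and 100% in the long run, and says it is still moving, reasoning that “the rate doesn't depend on how much solid is present”.

**The result.** The flask reaches 74.3% at 5.0 d: it is still moving, and the long run gives 100%.

    substrate + free catalyst ⇌ catalyst intermediate A (K = 42.0 L mol⁻¹, k = 4800 L mol⁻¹ h⁻¹)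
    solid reagent ⇌ partner, rate k2*(cs2 - [partner]) while solid is left; crystals form when [partner] > cs2 (solubility = 2.80 mM, k = 0.200 h⁻¹)
    catalyst intermediate B → free catalyst + product (k = 110 h⁻¹)
    partner ⇌ dormant form (K = 2.80, k = 0.170 h⁻¹)
    partner + catalyst intermediate A → catalyst intermediate B (k = 52000 L mol⁻¹ h⁻¹)

**Second flask.** My ledger left 26.6% of the substrate in this flask, and the flask holds 25.7% at 5.00 d, with free catalyst at 90.1% of its charge. A neighbour flask is charged with 6.0 × 10⁻⁶ M of free catalyst. Scaling the portion constant with that charge gives 0.298 d⁻¹, and the same four entries close at 57.1% product. That neighbour flask stands at 57.0%.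

The readings are calculated from invented constants, noise included.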